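**Retrosynthetic overview**

1. Atom labels: C1 = bridgehead carrying O7 and the C9 acyl group, C2 = CMe2, C3 = CH(prenyl), C4 = CH2, C5 = prenylated bridgehead, C6 = lactone C=O, C8 = bridging ketone. Ring A is the lactone C1–O7–C6–C5–C8 and ring B the carbocycle C1–C2–C3–C4–C5–C8. The route rests on the C2–C3 bond: C2 is a tertiary centre beside the fully substituted C1 and can be unmasked as a radical from a CO2H group, while C3 and the CH2 of its prenyl group are the β- and α-carbons of an enal hung on C5 through C4.
2. Last bond: the C3 prenyl alkene, by Wittig isopropylidenation of the C3–CH2CHO arm (17 → 20).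
3. Key disconnection C2–C3: ring B by photoredox decarboxylative 6-exo radical conjugate addition of acid 16, in which ring A already holds both arms cis.
4. Ring A first: C1–C2 by Reformatsky addition to the central carbonyl of a 2,3-diketo ester made from (R)-2-methylbutanoic acid, C5–C8 by Lacey–Dieckmann closure of the O-pent-4-enoyl ester, then cross-metathesis (C4 arm) and Tsuji–Trost prenylation at C5 anti to the C2 group.
5. Ring order: ring A (step 5), then ring B (step 10).

Key step: step 10

Remark: tetronic acids 10 and 12 are written as their 4-hydroxyfuran-2(5H)-one (enol) tautomers, and the labels C1–C9 and O7 are those of the overview.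

**Route**

Step 1
Reactants: 1 (2R)-2-methylbutanoic acid; 2 methyl (triphenyl-λ5-phosphanylidene)acetate
Product: 3 methyl (4R)-4-methyl-3-oxo-2-(triphenyl-λ5-phosphanylidene)hexanoate
Conditions: EDCI, DMAP (cat.), CH2Cl2, 0 °C → rt
Reagents that add atoms: none
Why: Carbodiimide-mediated C-acylation of the stabilised phosphorus ylide by the activated acid gives the keto ylide under nearly neutral conditions, so the α-stereocentre of the acid is not expected to epimerise.

Step 2
Reactants: 3 methyl (4R)-4-methyl-3-oxo-2-(triphenyl-λ5-phosphanylidene)hexanoate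
Product: 4 methyl (4R)-4-methyl-2,3-dioxohexanoate
Conditions: dimethyldioxirane (2.2 equiv, acetone solution), CH2Cl2, 0 °C; concentrated and used at once under anhydrous conditions
Reagents that add atoms: dimethyldioxirane, CC1(C)OO1
Why: Oxidative cleavage of the C=P bond of an acyl phosphorane by dimethyldioxirane is a standard entry to vicinal tricarbonyl compounds and should deliver the anhydrous 2,3-diketo ester without acid or base that could enolise the position α to C9.

Step 3
Reactants: 4 methyl (4R)-4-methyl-2,3-dioxohexanoate; 5 tert-butyl 2-bromo-2-methylpropanoate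
Product: 7 1-tert-butyl 4-methyl (3S)-3-hydroxy-2,2-dimethyl-3-[(2R)-2-methylbutanoyl]butanedioate, via Reformatsky reagent 6 (not isolated)
Conditions: 5, Zn dust (Me3SiCl-activated), THF, 40 °C; then 4, THF, −78 → −20 °C; aq NH4Cl; chromatographic separation of the C1 epimers
Reagents that add atoms: none
Why: Reformatsky addition of zinc enolate 6 goes to the central, most electrophilic carbonyl of the vicinal tricarbonyl (C1–C2 bond); the distant sec-butyl centre gives no useful facial bias, so both C1 epimers are expected and the (3S) epimer 7 is isolated by chromatography (preparative HPLC if needed), its configuration to be confirmed by X-ray analysis of a crystalline derivative.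

Step 4
Reactants: 7 1-tert-butyl 4-methyl (3S)-3-hydroxy-2,2-dimethyl-3-[(2R)-2-methylbutanoyl]butanedioate; 8 pent-4-enoic anhydride
Product: 9 1-tert-butyl 4-methyl (3S)-2,2-dimethyl-3-[(2R)-2-methylbutanoyl]-3-(pent-4-enoyloxy)butanedioate
Conditions: DMAP (1 equiv), Et3N, CH2Cl2, 0 → 40 °C
Reagents that add atoms: none
Why: DMAP-catalysed (Steglich-type) O-acylation through the acylpyridinium ion should esterify the hindered but acidified tertiary hydroxyl, and the absence of strong base or Lewis acid avoids retro-aldol cleavage and α-ketol rearrangement of the α-hydroxy β-keto ester.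

Step 5
Reactants: 9 1-tert-butyl 4-methyl (3S)-2,2-dimethyl-3-[(2R)-2-methylbutanoyl]-3-(pent-4-enoyloxy)butanedioate
Product: 10 tert-butyl 2-[(2R)-3-hydroxy-2-[(2R)-2-methylbutanoyl]-5-oxo-4-(prop-2-en-1-yl)-2,5-dihydrofuran-2-yl]-2-methylpropanoate
Conditions: LiN(SiMe3)2 (2.2 equiv), THF, −78 → 0 °C; then 1 M HCl
Reagents that add atoms: none
Why: Lacey–Dieckmann condensation, in which the pentenoate enolate attacks the methyl ester on C1 in a 5-exo-trig Claisen closure (C5–C8 bond, ring A) that formation of the tetronate anion makes irreversible, whereas aldol addition to the C9 ketone is reversible, the tert-butyl ester is too hindered to compete, and the low temperature limits enolisation at the sec-butyl centre.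

Step 6
Reactants: 10 tert-butyl 2-[(2R)-3-hydroxy-2-[(2R)-2-methylbutanoyl]-5-oxo-4-(prop-2-en-1-yl)-2,5-dihydrofuran-2-yl]-2-methylpropanoate; 11 (2Z)-but-2-ene-1,4-diol
Product: 12 tert-butyl 2-[(2R)-3-hydroxy-4-[(2E)-4-hydroxybut-2-en-1-yl]-2-[(2R)-2-methylbutanoyl]-5-oxo-2,5-dihydrofuran-2-yl]-2-methylpropanoate
Conditions: second-generation Hoveyda–Grubbs catalyst (H2IMes)Cl2Ru(=CH-C6H4-2-OiPr) (5 mol%), 11 (5 equiv), CH2Cl2, 40 °C
Reagents that add atoms: none
Why: Olefin cross-metathesis of the terminal allyl group with the symmetrical diol should give the (E)-allylic alcohol, and because no second alkene sits on C5 at this stage, ring-closing metathesis cannot intervene.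

Step 7
Reactants: 12 tert-butyl 2-[(2R)-3-hydroxy-4-[(2E)-4-hydroxybut-2-en-1-yl]-2-[(2R)-2-methylbutanoyl]-5-oxo-2,5-dihydrofuran-2-yl]-2-methylpropanoate; 13 3-methylbut-2-en-1-yl acetate (prenyl acetate)
Product: 14 tert-butyl 2-[(2S,4R)-4-[(2E)-4-hydroxybut-2-en-1-yl]-4-(3-methylbut-2-en-1-yl)-2-[(2R)-2-methylbutanoyl]-3,5-dioxooxolan-2-yl]-2-methylpropanoate
Conditions: Pd(PPh3)4 (5 mol%), Et3N (1.2 equiv), THF, 50 °C
Reagents that add atoms: none
Why: Tsuji–Trost allylic alkylation, in which the soft tetronate attacks the less hindered terminus of the π-prenyl palladium complex through carbon (O-allylation is reversible under the catalyst) and the electrophile comes to C5 on the face anti to the bulky C(CH3)2CO2tBu group of C1, so that the C5 quaternary centre forms with prenyl trans and the hydroxybutenyl arm cis to the C2 group.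

Step 8
Reactants: 14 tert-butyl 2-[(2S,4R)-4-[(2E)-4-hydroxybut-2-en-1-yl]-4-(3-methylbut-2-en-1-yl)-2-[(2R)-2-methylbutanoyl]-3,5-dioxooxolan-2-yl]-2-methylpropanoate
Product: 15 tert-butyl 2-[(2S,4R)-4-(3-methylbut-2-en-1-yl)-2-[(2R)-2-methylbutanoyl]-3,5-dioxo-4-[(2E)-4-oxobut-2-en-1-yl]oxolan-2-yl]-2-methylpropanoate
Conditions: MnO2 (activated, excess), CH2Cl2, rt
Reagents that add atoms: none
Why: Chemoselective allylic oxidation by MnO2 converts only the primary allylic alcohol into the conjugated (E)-enal that will act as radical acceptor, while the prenyl alkene, both ketones and the esters are left alone.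

Step 9
Reactants: 15 tert-butyl 2-[(2S,4R)-4-(3-methylbut-2-en-1-yl)-2-[(2R)-2-methylbutanoyl]-3,5-dioxo-4-[(2E)-4-oxobut-2-en-1-yl]oxolan-2-yl]-2-methylpropanoate
Product: 16 2-[(2S,4R)-4-(3-methylbut-2-en-1-yl)-2-[(2R)-2-methylbutanoyl]-3,5-dioxo-4-[(2E)-4-oxobut-2-en-1-yl]oxolan-2-yl]-2-methylpropanoic acid
Conditions: ZnBr2 (5 equiv), CH2Cl2, rt; dilute aq HCl work-up
Reagents that add atoms: none
Why: Lewis-acid-promoted tert-butyl ester cleavage (alkyl–oxygen fission with loss of 2-methylpropene) frees the C2 carboxylic acid without a strong protic acid, which could add to the prenyl alkene, and without base, which could open the non-enolisable β-keto lactone; the acid is taken on without chromatography.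

Step 10
Reactants: 16 2-[(2S,4R)-4-(3-methylbut-2-en-1-yl)-2-[(2R)-2-methylbutanoyl]-3,5-dioxo-4-[(2E)-4-oxobut-2-en-1-yl]oxolan-2-yl]-2-methylpropanoic acid
Product: 17 [(1S,3R,5S)-4,4-dimethyl-1-(3-methylbut-2-en-1-yl)-5-[(2R)-2-methylbutanoyl]-7,8-dioxo-6-oxabicyclo[3.2.1]octan-3-yl]acetaldehyde
Conditions: [Ir(dF(CF3)ppy)2(dtbbpy)]PF6 (2 mol%), K2HPO4 (1.2 equiv), degassed DMF (0.01 M), blue LEDs (450 nm), rt
Reagents that add atoms: none
Why: The excited trivalent iridium photocatalyst oxidises the potassium carboxylate of 16, CO2 is lost, and the nucleophilic tertiary C2 radical adds to C3, the β-carbon of the enal; the α-formyl radical so formed is reduced by the divalent iridium species to the enolate and protonated, which closes the catalytic cycle. The closest known reaction type is the visible-light photoredox decarboxylative radical conjugate addition (Giese reaction) of carboxylic acids, used here intramolecularly. Ring B (C1–C2–C3–C4–C5–C8) closes in the 6-exo-trig mode through the C2–C3 bond, which turns the furan-2,4-dione into the 6-oxabicyclo[3.2.1]octane-7,8-dione. The new C3 centre should arise from a chair-like transition state with the CH=CH–CHO chain pseudo-equatorial (exo), because the axial position points into the O7–C6 lactone bridge that spans C1 and C5. Ring closure has to be faster than migration of an acyl group from C1 to the C2 radical centre (3-exo attack on the C9 or C8 carbonyl) and must spare the prenyl alkene. The first is favoured by the cis placement of radical and acceptor on ring A (set in step 7), the gem-dimethyl group, high dilution and the polarity match of an electron-rich radical with an electron-poor enal, and the second follows from the trans, electron-rich prenyl group being out of reach.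

Step 11
Reactants: 17 [(1S,3R,5S)-4,4-dimethyl-1-(3-methylbut-2-en-1-yl)-5-[(2R)-2-methylbutanoyl]-7,8-dioxo-6-oxabicyclo[3.2.1]octan-3-yl]acetaldehyde; 18 triphenyl(propan-2-yl)phosphonium iodide
Product: 20 (1S,3S,5S)-4,4-dimethyl-1,3-bis(3-methylbut-2-en-1-yl)-5-[(2R)-2-methylbutanoyl]-6-oxabicyclo[3.2.1]octane-7,8-dione, via isopropylidenetriphenylphosphorane 19 (not isolated)
Conditions: 18, n-BuLi, THF, 0 °C; then 17, −78 → 0 °C
Reagents that add atoms: none
Why: Wittig olefination with the non-stabilised isopropylidene ylide should be fast at the unhindered aldehyde at low temperature, whereas the two ketones flanked by quaternary carbons and the lactone are too hindered to react, so the second prenyl group is formed without touching the stereocentres.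

**Compound list**

1 | (2R)-2-methylbutanoic acid | CC[C@@H](C)C(=O)O | starting material
2 | methyl (triphenyl-λ5-phosphanylidene)acetate | COC(=O)C=P(c1ccccc1)(c1ccccc1)c1ccccc1 | starting material
3 | methyl (4R)-4-methyl-3-oxo-2-(triphenyl-λ5-phosphanylidene)hexanoate | CC[C@@H](C)C(=O)C(C(=O)OC)=P(c1ccccc1)(c1ccccc1)c1ccccc1 | intermediate
4 | methyl (4R)-4-methyl-2,3-dioxohexanoate | CC[C@@H](C)C(=O)C(=O)C(=O)OC | intermediate
5 | tert-butyl 2-bromo-2-methylpropanoate | CC(C)(Br)C(=O)OC(C)(C)C | starting material
6 | (1-tert-butoxy-2-methyl-1-oxopropan-2-yl)zinc bromide (Reformatsky reagent) | CC(C)([Zn]Br)C(=O)OC(C)(C)C | intermediate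
7 | 1-tert-butyl 4-methyl (3S)-3-hydroxy-2,2-dimethyl-3-[(2R)-2-methylbutanoyl]butanedioate | CC[C@@H](C)C(=O)[C@](O)(C(=O)OC)C(C)(C)C(=O)OC(C)(C)C | intermediate
8 | pent-4-enoic anhydride | C=CCCC(=O)OC(=O)CCC=C | starting material
9 | 1-tert-butyl 4-methyl (3S)-2,2-dimethyl-3-[(2R)-2-methylbutanoyl]-3-(pent-4-enoyloxy)butanedioate | CC[C@@H](C)C(=O)[C@](OC(=O)CCC=C)(C(=O)OC)C(C)(C)C(=O)OC(C)(C)C | intermediate
10 | tert-butyl 2-[(2R)-3-hydroxy-2-[(2R)-2-methylbutanoyl]-5-oxo-4-(prop-2-en-1-yl)-2,5-dihydrofuran-2-yl]-2-methylpropanoate | CC[C@@H](C)C(=O)[C@]1(C(C)(C)C(=O)OC(C)(C)C)OC(=O)C(CC=C)=C1O | intermediate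
11 | (2Z)-but-2-ene-1,4-diol | OC/C=C\CO | starting material
12 | tert-butyl 2-[(2R)-3-hydroxy-4-[(2E)-4-hydroxybut-2-en-1-yl]-2-[(2R)-2-methylbutanoyl]-5-oxo-2,5-dihydrofuran-2-yl]-2-methylpropanoate | CC[C@@H](C)C(=O)[C@]1(C(C)(C)C(=O)OC(C)(C)C)OC(=O)C(C/C=C/CO)=C1O | intermediate
13 | 3-methylbut-2-en-1-yl acetate (prenyl acetate) | CC(=O)OCC=C(C)C | starting material
14 | tert-butyl 2-[(2S,4R)-4-[(2E)-4-hydroxybut-2-en-1-yl]-4-(3-methylbut-2-en-1-yl)-2-[(2R)-2-methylbutanoyl]-3,5-dioxooxolan-2-yl]-2-methylpropanoate | CC[C@@H](C)C(=O)[C@]1(C(C)(C)C(=O)OC(C)(C)C)OC(=O)[C@@](CC=C(C)C)(C/C=C/CO)C1=O | intermediate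
15 | tert-butyl 2-[(2S,4R)-4-(3-methylbut-2-en-1-yl)-2-[(2R)-2-methylbutanoyl]-3,5-dioxo-4-[(2E)-4-oxobut-2-en-1-yl]oxolan-2-yl]-2-methylpropanoate | CC[C@@H](C)C(=O)[C@]1(C(C)(C)C(=O)OC(C)(C)C)OC(=O)[C@@](CC=C(C)C)(C/C=C/C=O)C1=O | intermediate
16 | 2-[(2S,4R)-4-(3-methylbut-2-en-1-yl)-2-[(2R)-2-methylbutanoyl]-3,5-dioxo-4-[(2E)-4-oxobut-2-en-1-yl]oxolan-2-yl]-2-methylpropanoic acid | CC[C@@H](C)C(=O)[C@]1(C(C)(C)C(=O)O)OC(=O)[C@@](CC=C(C)C)(C/C=C/C=O)C1=O | intermediate
17 | [(1S,3R,5S)-4,4-dimethyl-1-(3-methylbut-2-en-1-yl)-5-[(2R)-2-methylbutanoyl]-7,8-dioxo-6-oxabicyclo[3.2.1]octan-3-yl]acetaldehyde | CC[C@@H](C)C(=O)[C@@]12OC(=O)[C@@](CC=C(C)C)(C[C@H](CC=O)C1(C)C)C2=O | intermediate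
18 | triphenyl(propan-2-yl)phosphonium iodide | CC(C)[P+](c1ccccc1)(c1ccccc1)c1ccccc1.[I-] | starting material
19 | triphenyl(propan-2-ylidene)-λ5-phosphane (isopropylidenetriphenylphosphorane) | CC(C)=P(c1ccccc1)(c1ccccc1)c1ccccc1 | intermediate
20 | (1S,3S,5S)-4,4-dimethyl-1,3-bis(3-methylbut-2-en-1-yl)-5-[(2R)-2-methylbutanoyl]-6-oxabicyclo[3.2.1]octane-7,8-dione | CC[C@@H](C)C(=O)[C@@]12OC(=O)[C@@](CC=C(C)C)(C[C@H](CC=C(C)C)C1(C)C)C2=O | target

**Step count and risks**

Total step count: 11. Longest linear sequence: 11 steps (1 → 20); all other inputs are purchased.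

Steps most likely to fail:

1. Step 10 (key step). The hindered, electron-poor carboxylate may be oxidised too slowly, or the C2 radical may be lost by 1,2-acyl migration or by reduction before it closes onto C3. Fallback, from 16 back to 17: the acid would be coupled with N-hydroxyphthalimide (N,N'-diisopropylcarbodiimide, DMAP cat., CH2Cl2) to the 1,3-dioxoisoindolin-2-yl ester of 16 F1. Single-electron reduction of this redox-active ester ([Ru(bpy)3](PF6)2, Hantzsch ester, iPr2NEt, blue LEDs, CH2Cl2) fragments it irreversibly to the same C2 radical without any carboxylate oxidation. After 6-exo closure, hydrogen-atom transfer from the Hantzsch ester would give 17 directly.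

2. Step 5. The ester enolate may be diverted by addition to the C9 ketone, the Claisen closure at the crowded C1 ester may be slow, and the amide base may epimerise the sec-butyl centre. Fallback, from 7 back to 10 (it also replaces the acylation of step 4): alcohol 7 would be esterified with mono-allyl malonate (DCC, CH2Cl2, through the carboalkoxyketene, which also eases acylation of the hindered hydroxyl) to the mixed allyl malonate F2. Its doubly activated methylene would close ring A under a weak base (DBU, THF, 0 °C) in the classical Lacey–Dieckmann sense to the 3-(allyloxycarbonyl)tetronic acid F3. Pd(PPh3)4 in THF would then bring about decarboxylative allylation (ionisation of the allyl ester, loss of CO2, C-allylation of the tetronate) to give 10.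

3. Step 3. Addition to the central carbonyl proceeds without facial discrimination, so half of the material is the wrong C1 epimer and the epimers may be hard to separate. Fallback, from 4 back to 7: the tricarbonyl would be combined with the silyl ketene acetal 1-tert-butoxy-2-methyl-1-(trimethylsilyloxy)prop-1-ene F4 (from tert-butyl 2-methylpropanoate, LiN(iPr)2, Me3SiCl) in a Mukaiyama aldol addition catalysed by a chiral divalent copper bis(oxazoline) Lewis acid, [Cu(tBu-box)](OTf)2. The catalyst binds the 1,2-dicarbonyl unit as a chelate and shields one face of the central carbonyl, and the ligand antipode that favours the (3S) carbinol would be chosen in a test run. The resulting trimethylsilyl ether of 7 F5 would be cleaved with HF·pyridine to return 7.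

**Further compounds**

F1 | step 10 | 1,3-dioxoisoindolin-2-yl 2-[(2S,4R)-4-(3-methylbut-2-en-1-yl)-2-[(2R)-2-methylbutanoyl]-3,5-dioxo-4-[(2E)-4-oxobut-2-en-1-yl]oxolan-2-yl]-2-methylpropanoate | CC[C@@H](C)C(=O)[C@]1(C(C)(C)C(=O)ON2C(=O)c3ccccc3C2=O)OC(=O)[C@@](CC=C(C)C)(C/C=C/C=O)C1=O
F2 | step 5 | 1-tert-butyl 4-methyl (3S)-2,2-dimethyl-3-[(2R)-2-methylbutanoyl]-3-{[3-oxo-3-(prop-2-en-1-yloxy)propanoyl]oxy}butanedioate | CC[C@@H](C)C(=O)[C@](OC(=O)CC(=O)OCC=C)(C(=O)OC)C(C)(C)C(=O)OC(C)(C)C
F3 | step 5 | prop-2-en-1-yl (5R)-5-(1-tert-butoxy-2-methyl-1-oxopropan-2-yl)-4-hydroxy-5-[(2R)-2-methylbutanoyl]-2-oxo-2,5-dihydrofuran-3-carboxylate | CC[C@@H](C)C(=O)[C@]1(C(C)(C)C(=O)OC(C)(C)C)OC(=O)C(C(=O)OCC=C)=C1O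
F4 | step 3 | 1-tert-butoxy-2-methyl-1-(trimethylsilyloxy)prop-1-ene | CC(C)=C(OC(C)(C)C)O[Si](C)(C)C
F5 | step 3 | 1-tert-butyl 4-methyl (3S)-2,2-dimethyl-3-[(2R)-2-methylbutanoyl]-3-(trimethylsilyloxy)butanedioate | CC[C@@H](C)C(=O)[C@](O[Si](C)(C)C)(C(=O)OC)C(C)(C)C(=O)OC(C)(C)C
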